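The readings come from a simulation for an exercise, and the scatter is random.

The ratio of target gained to substrate lost by 8.00 min in the epsilon run reads 0.814. In the epsilon run a reacted molecule of substrate still stands as target with about that chance, so a line drawn through its target readings already carries this toll.

the same everywhere: gas phase 110 mM (held)

| flask | substrate | remark | time |
|---|---|---|---|
| zeta | 0.26 M | the very flask that is asked about, followed so far |  |
| epsilon | 0.17 M | run made earlier |  |
| flask | 0.26 M |  | 8.0 min |

zeta run (percent of the substrate charged)

| time / s | target / % | substrate / % |
|---|---|---|
| 10.0 | 0 | 100.1 |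
| 12.0 | 0 | 100.0 |
| 20.0 | 0.4 | 99.1 |
| 40.0 | 1.0 | 99.5 |
| 60.0 | 0.4 | 98.7 |
| 90.0 | 1.0 | 98.8 |

epsilon run (percent of the substrate charged)

| time / min | target / % | substrate / % |
|---|---|---|
| 0.500 | 0 | 100.6 |
| 1.50 | 1.6 | 99.5 |
| 3.00 | 2.9 | 95.6 |
| 4.00 | 6.1 | 94.0 |
| 6.00 | 10.6 | 89.3 |
| 8.00 | 12.7 | 84.4 |

(readings scatter by 0.5 percentage points)

* the target standing at 8.0 min, as a percentage of the substrate charged
* the change that raises the amount of target at 8.0 min, in percent of the substrate charged most ("none" if none brings more than 2 percentage points) (Wednesday's / Tuesday's / none)
* amount of target at 8.0 min, in percent of the substrate charged, after Tuesday's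

- Wednesday's: doubling the transfer coefficient of the gas phase, all else as stated
- Tuesday's: doubling the saturation concentration of gas phase, all else as stated

- at the start none of the gas phase is in solution

I draw that line for the epsilon run through the mean of the readings from 1.50 min to 4.00 min and the mean of the last two. Its slope, 0.0195 /min, is what I carry: the target pace, the fraction of the charge turned into target per minute once the flask is running.

The lowest rung of the ladder is the lag. The line reaches zero at 1.02 min, a reading, and I take it as the delay left by the gas, none of which is in solution at the start. The zeta flask has been followed to 1.5 min. There the line gives 0.936% and the reading is 1.0%, so a pace per charge seems to pass from 0.17 M to 0.26 M, as it does for a substrate that is pseudo-first-order at given dissolved gas. That evidence is weak, with a scatter of 0.5 percentage points.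

The next rung is the asked 8.0 min, longer than the lag. The top rung is the half-life of the charge at this pace, 35.6 min, longer than 8.0 min, so I let the line run straight and commit to 13.6%.

Wednesday's halves the lag, by my reckoning, and earns 0.99 points, below the margin of 2 points. Tuesday's doubles the pace if the gas enters first order, which gives 27.2%, so I choose Tuesday's.

The forecast, differing from me in its figures, says 13%, Tuesday's and 24%, holding that “doubling saturation doubles the rate”. The flask gives 12.5% and Tuesday's, with 19.6%; the gains are 7.1 points for Tuesday's and 2.8 points for Wednesday's.

    gas phase ⇌ dissolved gas, rate k1*(csat - [dissolved gas]) (kL = 0.00540 /s)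
    substrate + dissolved gas → target (k = 0.00610 /M/s)
    dissolved gas + target → over-reacted product (k = 0.0120 /M/s)
    target ⇌ isomer of the product (K = 0.450, k = 2.70 × 10⁻⁴ /s)
    dissolved gas → decomposed reagent (k = 5.00 × 10⁻⁴ /s)

My line stands 1.1 points above the flask at 8.0 min, and my figure for Tuesday's stands above the 19.6%. My 0.99 points for Wednesday's stands below the flask's 2.8 points, which is more than the margin. The neighbour flask is the same charge stopped at 3.0 min. The same pace and lag give 3.86% of target there, and that flask holds 3.64%, with 96% of its substrate left.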